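Compare the two captures at one moment. I supposed that both nucleophiles competed for one common partner, each at a pace proportional to its own concentration. Target over other capture product would then equal s times first nucleophile over second nucleophile, with s a constant of the chemistry.

the same everywhere: substrate 0.43 M; second nucleophile 0.473 M
- south-east: first nucleophile 0.645 M; the very flask that is asked about, followed so far
- east: first nucleophile 0.43 M; run made earlier
- flask: first nucleophile 0.645 M; time 12 h

| run | time / h | target / % | other capture product / % |
|---|---|---|---|
| south-east | 0.250 | 0 | 0 |
| south-east | 0.500 | 1.2 | 3.5 |
| south-east | 1.00 | 0 | 2.2 |
| south-east | 2.00 | 0.8 | 5.7 |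
| south-east | 4.00 | 2.7 | 11.9 |
| east | 0.417 | 2.1 | 1.0 |
| east | 0.667 | 1.8 | 1.4 |
| east | 1.33 | 0.7 | 4.1 |
| east | 2.50 | 2.1 | 7.9 |
| east | 5.00 | 2.5 | 16.1 |

(readings scatter by 1 percentage point)

* share of target in target plus other capture product at 15 min
* share of target in target plus other capture product at 2.0 h
* share of target in target plus other capture product at 12 h

I read s separately from two runs, using the latest reading of each and the charged concentrations, and got 0.166 from the south-east run and 0.171 from the east run. Their mean, 0.169, is my reading of s, the target formed per other capture product with the two nucleophiles at equal concentration: the selectivity factor. With target readings near 2.7% and a scatter of 1 percentage point, it remained a rough figure.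

The first east reading parted from this, giving 2.31. There the rule expected 0.153% target, but 2.1% was read. The south-east run, richer in first nucleophile, read 0% target at 1.00 h, so I took the early east reading for scatter.

For the start of the flask I reckoned a ratio of 0.230, a share of 18.7%. Then came the drift. Extending the south-east pace, I estimated 35.7% other capture product at 12 h, which put second nucleophile at 0.319 M and first nucleophile at 0.610 M in my reckoning. My ratio of formation thus came to 0.322 there, and averaging it with the start gave me a share of 21.6% at 12 h.

The forecast said 24% at 15 min, 19% at 2.0 h and 15% at 12 h, “drifting down slightly with time”, so it differed from my rising share.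

The flask gave 16.3% at 15 min, 16.6% at 2.0 h and 18.2% at 12 h, a share rising. Its 16.3% at 15 min stood lower than my start share of 18.7%, and its 18.2% at 12 h lower than my 21.6%.

    second nucleophile + intermediate → other capture product (k = 1900 M⁻¹ h⁻¹)
    first nucleophile + intermediate → target (k = 270 M⁻¹ h⁻¹)
    substrate → intermediate (k = 0.0390 h⁻¹)

A neighbouring flask was charged with 1.2 M of second nucleophile, its other charges and time held as in the flask. The same s gave it a start ratio of 0.0906, a share of 8.31%. At 15 min it gave 7.11%, and at 12 h it gave 7.47%, with 88% of its second nucleophile left.

The data were generated by integration with constants of no real substance, noise included.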